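The readings are simulated for an exercise, noise included.

5 flasks and 6 questions come down to one: when you hand in the substrate slowly, does the catalyst keep up with you?

common to all: free catalyst 0.5 mol%

| run | substrate | reagent | remark | time |
|---|---|---|---|---|
| autumn | 0.20 M | 1.2 equiv | run made earlier |  |
| midnight | 0.40 M | 1.2 equiv | run made earlier |  |
| birch | 0.20 M | 1.20 equiv | everything together at the start | 6.0 min |
| alder | 0.20 M (fed, over 5.0 min) | 1.20 equiv | all else is in the flask from the start; the feed brings no volume worth counting | 6.0 min |
| maple | 0.20 M | 1.20 equiv (fed, over 5.0 min) | all else is in the flask from the start; the feed brings no volume worth counting | 6.0 min |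
| cedar | 0.20 M (fed, over 30 s) | 1.20 equiv | all else is in the flask from the start; the feed brings no volume worth counting | 6.0 min |
| elm | 0.20 M (in portions, 5, over 5.0 min) | 1.20 equiv | first portion at the start, last at 5.0 min | 6.0 min |

- autumn (time / min: target / %, side product / %): 0.250: 3.9, 0.3; 0.667: 10.9, 2.4; 1.33: 20.5, 7.3; 2.00: 30.1, 14.3; 3.00: 42.5, 21.8; 4.00: 53.7, 27.9
- midnight (time / s: target / %, side product / %): 12.0: 4.9, 1.5; 25.0: 10.0, 3.3; 40.0: 15.4, 6.4; 50.0: 20.2, 8.5; 60.0: 23.5, 11.3; 80.0: 30.5, 15.9

(each reading ± 0.3 percentage points)



- the best flask by share of target in target plus side product; "all alike" if 1.5 percentage points covers them all (birch / alder / maple / cedar / elm / all alike)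
- share of target in target plus side product at the end, birch
- share of target in target plus side product at the end, alder
- share of target in target plus side product at the end, maple
- share of target in target plus side product at the end, cedar
- share of target in target plus side product at the end, elm

Start with the autumn run, where the target climbs nearly in a straight line while the substrate falls, from 10.9 % at 0.667 min to 30.1 % at 2.00 min, and this reads as a rate of 0.0288 M min⁻¹. Divide the charge by that rate and you get 6.94 min: call this the turnover time, the time the catalyst needs to pass the whole charge into target at its straight-line rate.

Now set the times of the flasks against it, shortest first. Cedar's feed of 30 s is far shorter than the turnover time, so you should expect cedar to behave as birch does, everything together at the start. Elm's portions arrive every 1.25 min, but at the straight-line rate of the autumn run each one reckons to 1.39 min of passing into target, so you should expect each portion to land on the remains of the last. Alder's feed of 5.0 min is also shorter than the turnover time, so in alder too the substrate should build up rather than stay near zero.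

My own reckoning, which puts no figure on the shares, is therefore that cedar tracks birch and that alder and elm still hold substrate at 6.0 min.

The forecast names alder as best and gives birch 66 %, alder 80 %, maple 60 %, cedar 67 % and elm 79 %, holding that alder's feed “barely exceeds target rate”.

The simulation gives birch 68.4 %, alder 74.0 %, maple 64.6 %, cedar 68.4 % and elm 76.1 %, so elm comes first, ahead of alder by more than the margin.

    reagent + free catalyst ⇌ catalyst intermediate A (K = 1.40 M⁻¹, k = 380 M⁻¹ s⁻¹)
    substrate + by-product → side product (k = 0.0810 M⁻¹ s⁻¹)
    catalyst intermediate C → free catalyst + target (k = 5.00 s⁻¹)
    substrate + catalyst intermediate B → catalyst intermediate C (k = 310 M⁻¹ s⁻¹)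
    catalyst intermediate A → by-product + catalyst intermediate B (k = 2.50 s⁻¹)

In elm at 2.58 min, substrate is used twice as fast by the path to catalyst intermediate C as by the path to side product, and 8.24 % of the charge still stands at 6.00 min, with the turnover time of 6.94 min longer than the 5.0 min over which the portions of elm came. Now take the neighbour, elm with 1.2 mol% of free catalyst: if you assume that the rate follows the catalyst, the turnover time reckons to 2.89 min, shorter than the 5.0 min of the portions. That flask gives a share of 87.5 %, with 0.0557 % of the substrate left.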